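**Retrosynthetic overview**

1. Feature: the benzene ring carries OH on C2', C4' and C6' and, on C1' between two of them, the ketone carbon C1 of the C16 chain (C1 ketone to C16 methyl, S-carbinol at C13). This pattern is the cyclised, enolised form of a linear 3,5,7-triketo ester.
2. Ring (the only one, closed in step 8): the C1'–C2' ring bond is cut to give methyl (S)-19-silyloxy-3,5,7-trioxodocosanoate. In the forward sense its C6 methylene closes on the C1 ester (Claisen) and the trione aromatises.
3. Triketo ester: the C6–C7 bond comes from acylating the trianion of methyl 3,5-dioxohexanoate (from dehydroacetic acid) with the Weinreb amide of (S)-13-silyloxyhexadecanoic acid.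
4. C16 acid: the C11–C12 bond comes from copper-catalysed opening of (S)-1,2-epoxypentane (source of the one stereocentre) by undec-10-enylmagnesium bromide. The terminal alkene is the latent carboxyl (hydroboration, then oxidation).
5. The silyl ether is removed last.

Key step: step 8

Assumption: (S)-1,2-epoxypentane is taken as a purchasable enantiopure building block (it is also what hydrolytic kinetic resolution of the racemic epoxide leaves behind).

**Route**

Step 1
Reactants: 1 11-bromoundec-1-ene; 2 (S)-1,2-epoxypentane
Product: 4 (S)-hexadec-15-en-4-ol, via undec-10-enylmagnesium bromide 3 (not isolated)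
Conditions: Mg, THF, 40 °C; then CuBr·SMe2 (10 mol%), 2 (0.8 equiv), THF, −30 → 0 °C; 1 M HCl aq.
Reagents that add atoms: magnesium, [Mg] (kept only in intermediate 3)
Why: Copper-catalysed Grignard opening of a terminal epoxide is an SN2 attack at the unsubstituted CH2, so the C11–C12 bond forms without touching the C–O stereocentre of 2, which is carried over as the (S)-carbinol.

Step 2
Reactants: 4 (S)-hexadec-15-en-4-ol
Product: 5 (S)-tert-butyl(hexadec-15-en-4-yloxy)dimethylsilane
Conditions: TBSCl, imidazole, DMF, rt
Reagents that add atoms: tert-butyldimethylsilyl chloride, CC(C)(C)[Si](C)(C)Cl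
Why: Imidazole-promoted silylation (Corey protocol) of the secondary alcohol occurs at oxygen only, leaves the configuration untouched and masks the carbinol for the oxidation and the strongly basic steps that follow.

Step 3
Reactants: 5 (S)-tert-butyl(hexadec-15-en-4-yloxy)dimethylsilane
Product: 7 (S)-13-(tert-butyldimethylsilyloxy)hexadecan-1-ol, via B-alkyl-9-BBN adduct 6 (not isolated)
Conditions: 9-BBN (0.5 M in THF), 0 °C → rt; then 3 M NaOH aq., 30% H2O2, 0 °C → rt
Reagents that add atoms: hydrogen peroxide, OO (source of the hydroxyl oxygen); 9-borabicyclo[3.3.1]nonane, B1C2CCCC1CCC2 (boron kept only in intermediate 6)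
Why: Brown hydroboration with the bulky 9-BBN places boron on the terminal carbon of the monosubstituted alkene and alkaline peroxide replaces it by OH, giving the anti-Markovnikov primary alcohol while the silyl ether survives the brief basic treatment.

Step 4
Reactants: 7 (S)-13-(tert-butyldimethylsilyloxy)hexadecan-1-ol
Product: 8 (S)-13-(tert-butyldimethylsilyloxy)hexadecanoic acid
Conditions: TEMPO (20 mol%), PhI(OAc)2 (2.2 equiv), MeCN/CH2Cl2/H2O, rt
Reagents that add atoms: water, O
Why: Oxoammonium (TEMPO) catalysed oxidation with PhI(OAc)2 as terminal oxidant takes the primary alcohol through the aldehyde hydrate to the acid under nearly neutral aqueous conditions that a secondary TBS ether tolerates.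

Step 5
Reactants: 8 (S)-13-(tert-butyldimethylsilyloxy)hexadecanoic acid
Product: 10 (S)-13-(tert-butyldimethylsilyloxy)-N-methoxy-N-methylhexadecanamide, via acyl imidazolide 9 (not isolated)
Conditions: 1,1'-carbonyldiimidazole, CH2Cl2, rt; then MeNH(OMe)·HCl, rt
Reagents that add atoms: N,O-dimethylhydroxylamine hydrochloride, CNOC.Cl; 1,1'-carbonyldiimidazole, O=C(n1ccnc1)n1ccnc1 (imidazole kept only in intermediate 9)
Why: Activation of the acid as its N-acylimidazole and aminolysis by N,O-dimethylhydroxylamine is a standard Weinreb amide synthesis that cannot affect the remote silyl ether or the stereocentre.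

Step 6
Reactants: 11 dehydroacetic acid
Product: 12 methyl 3,5-dioxohexanoate
Conditions: Mg(OMe)2 (2.2 equiv), MeOH, reflux; then 1 M HCl aq., 0 °C
Reagents that add atoms: methanol, CO (delivered as magnesium methoxide, C[O-].C[O-].[Mg+2])
Why: Methoxide opens the pyranone lactone and removes the 3-acetyl group by retro-Claisen cleavage as methyl acetate, the magnesium chelate of the 3,5-dioxo ester shielding it from further cleavage; this is the known methanolysis of dehydroacetic acid.

Step 7
Reactants: 12 methyl 3,5-dioxohexanoate (2 equiv); 10 (S)-13-(tert-butyldimethylsilyloxy)-N-methoxy-N-methylhexadecanamide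
Product: 14 methyl (S)-19-(tert-butyldimethylsilyloxy)-3,5,7-trioxodocosanoate, via trilithium trienolate 13 (not isolated)
Conditions: LiN(iPr)2 (3.2 equiv per 12), THF, −78 → 0 °C; then 10, −78 → 0 °C; AcOH, −78 °C; crude ester taken on promptly
Reagents that add atoms: lithium diisopropylamide, [Li+].CC(C)[N-]C(C)C (lithium kept only in intermediate 13)
Why: Three equivalents of LiN(iPr)2 deprotonate C2, C4 and finally the C6 methyl of 12, and the last-formed, most basic terminal carbanion of trianion 13 attacks the Weinreb amide (Claisen-type C-acylation of a 1,3-dicarbonyl polyanion); the chelated tetrahedral adduct persists until the acidic quench, which prevents proton transfer to unreacted trianion and double addition.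

Step 8
Reactants: 14 methyl (S)-19-(tert-butyldimethylsilyloxy)-3,5,7-trioxodocosanoate
Product: 16 (S)-13-(tert-butyldimethylsilyloxy)-1-(2,4,6-trihydroxyphenyl)hexadecan-1-one, via 2-acylcyclohexane-1,3,5-trione 15 (not isolated)
Conditions: Mg(OMe)2 (6 equiv), MeOH, reflux, Ar; then 0.5 M HCl aq., 0 °C, rapid extraction
Reagents that add atoms: none
Why: Excess Mg(OMe)2 turns 14 into a magnesium-chelated polyenolate in which the C3, C5 and C7 ketones are enolised and so switched off as electrophiles, while C6 (between the C5 and C7 carbonyls) stays nucleophilic and the C1 methyl ester is the one carbonyl still open to attack; C6 adds to C1, methoxide leaves to give trione 15, and tautomerisation to the aromatic triol makes the closure irreversible. The closest known reaction is the base-induced Claisen (Dieckmann-type) cyclisation of 3,5,7-triketo esters to acylphloroglucinols, the laboratory counterpart of the ring closure carried out by chalcone-synthase-type polyketide synthases. The single ring closes in a 6-exo-trig mode (enolate carbon C6 onto the exocyclic C1=O), forming the bond between the acyl-bearing ring carbon and a neighbouring C–OH carbon, so ring and aryl ketone arise together and only one acyl group can be present. No stereocentre is formed, and the silyloxy centre at C19, eleven methylenes from the nearest carbonyl, cannot epimerise. The selectivity needed is Claisen closure (C6 to C1) over aldol closure (C2 to C7, leading to a 6-alkylresorcylate) and over pyrone formation through oxygen; it is secured by full enolisation of the ketones in anhydrous methoxide with the divalent magnesium counter-ion, by the matched methyl ester/methoxide pair, and by the exclusion of water, which would saponify the ester and divert material to the aldol pathway.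

Step 9
Reactants: 16 (S)-13-(tert-butyldimethylsilyloxy)-1-(2,4,6-trihydroxyphenyl)hexadecan-1-one
Product: 17 (S)-13-hydroxy-1-(2,4,6-trihydroxyphenyl)hexadecan-1-one (CNP0242597.1)
Conditions: HF (48% aq.), MeCN, 0 °C → rt
Reagents that add atoms: none
Why: Acid-assisted fluoride cleavage of the Si–O bond frees the C13 alcohol without breaking a bond at the stereocentre, and the non-basic medium avoids phenoxide formation and air oxidation of the electron-rich triol.

**Compound list**

1 | 11-bromoundec-1-ene | C=CCCCCCCCCCBr | starting material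
2 | (S)-1,2-epoxypentane [(S)-2-propyloxirane] | CCC[C@H]1CO1 | starting material
3 | undec-10-enylmagnesium bromide | C=CCCCCCCCCC[Mg]Br | intermediate (not isolated)
4 | (S)-hexadec-15-en-4-ol | CCC[C@H](O)CCCCCCCCCCC=C | intermediate
5 | (S)-tert-butyl(hexadec-15-en-4-yloxy)dimethylsilane | CCC[C@H](O[Si](C)(C)C(C)(C)C)CCCCCCCCCCC=C | intermediate
6 | 9-[(13S)-13-(tert-butyldimethylsilyloxy)hexadecyl]-9-borabicyclo[3.3.1]nonane | CCC[C@H](O[Si](C)(C)C(C)(C)C)CCCCCCCCCCCCB1C2CCCC1CCC2 | intermediate (not isolated)
7 | (S)-13-(tert-butyldimethylsilyloxy)hexadecan-1-ol | CCC[C@H](O[Si](C)(C)C(C)(C)C)CCCCCCCCCCCCO | intermediate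
8 | (S)-13-(tert-butyldimethylsilyloxy)hexadecanoic acid | CCC[C@H](O[Si](C)(C)C(C)(C)C)CCCCCCCCCCCC(=O)O | intermediate
9 | 1-[(13S)-13-(tert-butyldimethylsilyloxy)hexadecanoyl]imidazole | CCC[C@H](O[Si](C)(C)C(C)(C)C)CCCCCCCCCCCC(=O)n1ccnc1 | intermediate (not isolated)
10 | (S)-13-(tert-butyldimethylsilyloxy)-N-methoxy-N-methylhexadecanamide | CCC[C@H](O[Si](C)(C)C(C)(C)C)CCCCCCCCCCCC(=O)N(C)OC | intermediate
11 | dehydroacetic acid (3-acetyl-4-hydroxy-6-methyl-2H-pyran-2-one) | CC(=O)C1=C(O)C=C(C)OC1=O | starting material
12 | methyl 3,5-dioxohexanoate | COC(=O)CC(=O)CC(C)=O | intermediate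
13 | trilithium trienolate (trianion) of methyl 3,5-dioxohexanoate | [Li+].[Li+].[Li+].COC([O-])=CC([O-])=CC([O-])=C | intermediate (not isolated)
14 | methyl (S)-19-(tert-butyldimethylsilyloxy)-3,5,7-trioxodocosanoate (drawn as the triketo tautomer) | CCC[C@H](O[Si](C)(C)C(C)(C)C)CCCCCCCCCCCC(=O)CC(=O)CC(=O)CC(=O)OC | intermediate
15 | 2-[(13S)-13-(tert-butyldimethylsilyloxy)hexadecanoyl]cyclohexane-1,3,5-trione | CCC[C@H](O[Si](C)(C)C(C)(C)C)CCCCCCCCCCCC(=O)C1C(=O)CC(=O)CC1=O | intermediate (not isolated)
16 | (S)-13-(tert-butyldimethylsilyloxy)-1-(2,4,6-trihydroxyphenyl)hexadecan-1-one | CCC[C@H](O[Si](C)(C)C(C)(C)C)CCCCCCCCCCCC(=O)c1c(O)cc(O)cc1O | intermediate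
17 | (S)-13-hydroxy-1-(2,4,6-trihydroxyphenyl)hexadecan-1-one | CCC[C@H](O)CCCCCCCCCCCC(=O)c1c(O)cc(O)cc1O | target

**Count and risks**

Total steps: 9. Longest linear sequence: 8 steps (steps 1, 2, 3, 4, 5, 7, 8, 9); step 6 is a one-step side branch.

Risk 1, step 8. The polyenolate may close in the aldol sense (C2 onto the C7 ketone) or lactonise through an enol oxygen to a pyrone instead of undergoing the Claisen closure, or remain as an unreactive chelate. The fallback attaches a preformed phloroglucinol ring instead of building it; it sets out from Weinreb amide 10 and returns at target 17. Phloroglucinol is converted with MOMCl and iPr2NEt in CH2Cl2 into 1,3,5-tris(methoxymethoxy)benzene F1. Lithiation with n-BuLi in THF at 0 °C, directed by the two flanking acetal oxygens, gives [2,4,6-tris(methoxymethoxy)phenyl]lithium F2. Addition of F2 to 10 at −78 °C → rt, with an aqueous NH4Cl quench, should give (S)-13-(tert-butyldimethylsilyloxy)-1-[2,4,6-tris(methoxymethoxy)phenyl]hexadecan-1-one F3. HCl in MeOH at 40 °C then removes the three acetal groups and the silyl ether in one operation to give 17.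

Risk 2, step 7. The third deprotonation of 12 may be incomplete, proton exchange between the trianion and the amide or product may stop the acylation, and the triketo ester may cyclodehydrate to pyrones during work-up. The fallback keeps the ester end masked as a dioxinone until the carbon chain is complete; it sets out from Weinreb amide 10 and returns at triketo ester 14. Commercial 2,2,6-trimethyl-4H-1,3-dioxin-4-one is acetylated through its lithium dienolate (LiN(SiMe3)2, THF, −78 °C; AcCl) to 2,2-dimethyl-6-(2-oxopropyl)-4H-1,3-dioxin-4-one F4. Two equivalents of LiN(iPr)2 give the dilithium dianion of the keto-dioxinone F5, whose terminal carbon is acylated by 10 (AcOH quench) to give the (S)-silyloxy diketo-dioxinone F6. Heating F6 in toluene with MeOH at 110 °C expels acetone by retro-hetero-Diels–Alder fragmentation, and the resulting (S)-silyloxy triketo acylketene F7 is trapped by methanol as 14.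

Risk 3, step 1. Wurtz-type homocoupling while the long-chain Grignard reagent forms, and bromohydrin formation by magnesium bromide opening of the epoxide, may consume the enantiopure epoxide. The fallback replaces the Grignard reagent by a sulfone-stabilised carbanion; it sets out from bromide 1 (with epoxide 2) and returns at alcohol 4. Displacement of bromide in 1 with PhSO2Na in DMF at 60 °C gives phenyl undec-10-enyl sulfone F8. Deprotonation with n-BuLi in THF at −78 °C gives the α-lithio sulfone F9, which opens 2 at its CH2 terminus in the presence of BF3·OEt2 to give (4S)-6-(phenylsulfonyl)hexadec-15-en-4-ol F10, a mixture of epimers at the sulfonyl carbon that is of no consequence. Reductive desulfonylation with Na(Hg) and Na2HPO4 in MeOH at −20 °C then gives 4.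

**Further compounds**

F1 | step 8 | 1,3,5-tris(methoxymethoxy)benzene | COCOc1cc(OCOC)cc(OCOC)c1
F2 | step 8 | [2,4,6-tris(methoxymethoxy)phenyl]lithium | [Li]c1c(OCOC)cc(OCOC)cc1OCOC
F3 | step 8 | (S)-13-(tert-butyldimethylsilyloxy)-1-[2,4,6-tris(methoxymethoxy)phenyl]hexadecan-1-one | CCC[C@H](O[Si](C)(C)C(C)(C)C)CCCCCCCCCCCC(=O)c1c(OCOC)cc(OCOC)cc1OCOC
F4 | step 7 | 2,2-dimethyl-6-(2-oxopropyl)-4H-1,3-dioxin-4-one | CC(=O)CC1=CC(=O)OC(C)(C)O1
F5 | step 7 | dilithium dianion of 2,2-dimethyl-6-(2-oxopropyl)-4H-1,3-dioxin-4-one | [Li+].[Li+].C=C([O-])C=C1C=C([O-])OC(C)(C)O1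
F6 | step 7 | 6-[(17S)-17-(tert-butyldimethylsilyloxy)-2,4-dioxoicosyl]-2,2-dimethyl-4H-1,3-dioxin-4-one | CCC[C@H](O[Si](C)(C)C(C)(C)C)CCCCCCCCCCCC(=O)CC(=O)CC1=CC(=O)OC(C)(C)O1
F7 | step 7 | (19S)-19-(tert-butyldimethylsilyloxy)-3,5,7-trioxodocos-1-en-1-one (acylketene) | CCC[C@H](O[Si](C)(C)C(C)(C)C)CCCCCCCCCCCC(=O)CC(=O)CC(=O)C=C=O
F8 | step 1 | phenyl undec-10-enyl sulfone | C=CCCCCCCCCCS(=O)(=O)c1ccccc1
F9 | step 1 | [1-(phenylsulfonyl)undec-10-enyl]lithium | [Li]C(CCCCCCCCC=C)S(=O)(=O)c1ccccc1
F10 | step 1 | (4S)-6-(phenylsulfonyl)hexadec-15-en-4-ol | CCC[C@H](O)CC(CCCCCCCCC=C)S(=O)(=O)c1ccccc1
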